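| flask | substrate | partner | temperature | remark | time |
|---|---|---|---|---|---|
| midnight | 0.050 M | 0.12 M | 85 °C | run made earlier |  |
| summer | 0.20 M | 0.12 M | 102 °C | run made earlier |  |
| dusk | 0.10 M | 0.24 M | 85 °C | run made earlier |  |
| south-west | 0.10 M | 0.120 M | 90 °C |  | 12 min |
| north-east | 0.10 M | 0.120 M | 115 °C |  | 12 min |
| east | 0.10 M | 0.120 M |  | at 90 °C until 8.0 min, from then on at 115 °C | 12 min |

| run | time / min | target / % | substrate / % |
|---|---|---|---|
| midnight | 0.417 | 0 | 96.5 |
| midnight | 1.00 | 0 | 89.2 |
| midnight | 2.00 | 0.7 | 78.8 |
| midnight | 3.00 | 0.1 | 69.1 |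
| midnight | 4.00 | 0 | 61.7 |
| midnight | 6.00 | 2.1 | 49.4 |
| midnight | 8.00 | 1.8 | 38.6 |
| summer | 0.500 | 0.1 | 73.8 |
| summer | 1.00 | 0.9 | 54.4 |
| summer | 1.50 | 2.1 | 39.8 |
| summer | 2.00 | 1.7 | 29.7 |
| summer | 3.00 | 6.5 | 18.7 |
| summer | 4.00 | 10.2 | 12.9 |
| dusk | 1.33 | 1.1 | 85.7 |
| dusk | 3.00 | 0.6 | 67.8 |
| dusk | 4.00 | 2.0 | 62.2 |
| dusk | 6.00 | 3.7 | 49.6 |
| dusk | 8.00 | 5.4 | 37.4 |

(standard deviation of a reading: 1 percentage point)

1. the flask with the highest amount of target, in percent of the substrate charged ("all alike" if they lie within 1.5 percentage points) (south-west / north-east / east / all alike)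
2. final target, as a percentage of the substrate charged, in south-west
3. final target, as a percentage of the substrate charged, in north-east
4. final target, as a percentage of the substrate charged, in east

**Question.** Substrate lost over target found stands at 34.1 in the last midnight reading. What do you make of that ratio?

**Answer.** Leaving substrate and arriving at target are separate events, so I time the leaving first. Its rate integrates in closed form: if the loss is first order, [substrate]/[substrate at the start] = exp(−kt).

**Question.** Is it first order?

**Answer.** The last midnight reading gives k = 0.119 min⁻¹. The last dusk reading, with twice the substrate and twice the partner, gives 0.123 min⁻¹, level with midnight at the same temperature.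

**Question.** The summer run gives 0.512 min⁻¹ from its last reading. Why would you take another?

**Answer.** Its reading at 2.00 min gives 0.607 min⁻¹, faster, so the curve flattens late. I take the earlier figure, and I expect substrate to stand above my reckoning once little of it remains.

**Question.** And at 90 °C?

**Answer.** Taking ln k as straight in temperature between the two runs gives 0.192 min⁻¹. So the substrate lifetime, the first-order time constant 1/k, is 5.20 min. East's change at 8.0 min comes after 1.54 lifetimes, which by this estimate leaves 21.5% of the substrate. By the same estimate south-west at 12 min keeps 9.97%.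

**Question.** Left for where?

**Answer.** The lifetime does not say. I commit to these substrate figures and give no target figure of my own.

The forecast does give target figures. It holds that “Substrate loss is first order and ignores partner.” It names north-east as the highest, with 11% in south-west, 59% in north-east and 35% in east.

The flasks gave 13.0% target in south-west, 45.0% in north-east and 29.7% in east, so north-east leads as forecast, but it stands 14 percentage points below the forecast's figure.

    substrate → open intermediate (k = 0.100 min⁻¹, Ea = 114 kJ mol⁻¹)
    partner → second intermediate (k = 0.140 min⁻¹, Ea = 108 kJ mol⁻¹)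
    open intermediate + second intermediate → target (k = 0.790 L mol⁻¹ min⁻¹, Ea = 61.0 kJ mol⁻¹)
    2 open intermediate → homo product (k = 0.970 L mol⁻¹ min⁻¹, Ea = 83.0 kJ mol⁻¹)
    substrate ⇌ dormant form (K = 5.70, k = 0.100 min⁻¹, Ea = 100 kJ mol⁻¹, ΔH = −33.0 kJ mol⁻¹)
    (constants at 90 °C)

East held 22.2% substrate at the change, against 21.5% reckoned from the lifetime of 5.20 min, and south-west ended at 11.9% against 9.97%. The neighbour of east charged with 0.25 M substrate ended at 3.82% substrate, level with east at 3.82%, and with 19.7% target. At the start of east, the making of open intermediate and the loss to dormant form, forward steps alone, ran at a ratio of 1.0. At the change in east, dormant form held 37.2% and open intermediate 26.4%.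

The earlier runs and the new flask were generated by integration with constants of no real substance; noise was put on by code.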